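## Structural features

The target is a ten-membered carbocycle (C1–C10) holding a 1,5-diene: a Z-trisubstituted olefin C1=C10 and an E-trisubstituted olefin C4=C5, each with a methyl group on its fully substituted carbon (C10, C4). An α-methylene-γ-butyrolactone (O6–C12(=O)–C11(=C13H2)–C7–C6) is trans-fused to this ring across C6–C7, and C7 is a fully substituted carbinol. C6, C7, C8 and C9 are four contiguous oxygenated stereocentres (6R,7R,8R,9R), the D-manno pattern if C11 on C7 is read in place of hydrogen, and their oxygens all differ in function (lactone oxygen, tertiary alcohol, ester, allylic secondary alcohol). O8 carries (2S,3R)-2,3-dimethyloxirane-2-carboxylate, the epoxide of tiglic acid, which adds two stereocentres outside the ring. The fragile groups are the exocyclic enoate (conjugate addition), the tertiary C7–O bond β to the lactone carbonyl (elimination or retro-aldol cleavage under base), the glycidic ester (acid, Lewis acid, nucleophiles), the O8 ester between two free hydroxyls (acyl migration) and the medium-ring diene (transannular cyclisation under strong acid). The real difficulty is closing a strained ring with two defined trisubstituted olefins while keeping four neighbouring oxygens distinguishable, and adding the lactone late without enolate chemistry. The key step exploits the fact that O6–C6–C7–C11≡C13 is a homopropargylic alcohol, so that the lactone ring is this unit plus one molecule of carbon monoxide (C12). The structures used below for the cyclisation substrate 27 and its product 28 were checked centre by centre against the target and agree with it, so no structural correction is required.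

## Logic of the disconnections

29 ⇒ 28. Two O–Si bonds (O7, O9) are cut. Silyl ethers are the only masks left at the end and fall to buffered fluoride. The forward step must spare the oxirane and the Michael acceptor and must not let the O8 acyl group move.

28 ⇒ 27 + CO. The bonds C12–O6 and C11–C12 are cut. This removes the whole lactone ring and its carbonyl carbon, leaves a terminal alkyne, and creates no stereocentre. The forward step needs O6–H as the only free hydroxyl and conditions without base.

27 ⇒ 26 ⇒ 25. The O6–benzyl bond and the O7–Si bond are cut. O6 needs a mask that chelates (for the C7 addition) and that is removed oxidatively beside silyl ethers. O7 is silylated only after O8 is acylated, because a free tertiary hydroxyl does not compete in the esterification. The forward steps demand a silyl triflate that leaves the oxirane alone and a buffered quinone oxidation.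

25 ⇒ 19 + 23. The ester C(=O)–O8 bond is cut, which makes the route convergent. The forward step must acylate the hindered secondary O8–H selectively beside the tertiary O7–H and must activate a glycidic acid without opening it.

23 ⇒ 22 ⇒ 21 ⇒ 20. The carboxyl oxidation level and both C–O bonds of the oxirane are removed. Both oxirane stereocentres then come from one reagent-controlled epoxidation of an E-allylic alcohol, which has to deliver oxygen to the correct face (D-tartrate).

19 ⇒ 18 ⇒ 17. The O9–Si bond is cut and the O8/O9 pair is tied back into a dioxolane. The two oxygens then travel as one unit through the ring synthesis. The price is a regioselective silylation of O9 beside O8 in the forward direction.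

17 ⇒ 16. The C7–C11 bond is cut (ethynyl anion plus ketone). This removes the quaternary centre and the alkyne. The forward addition must attack one face of the ring ketone, to be secured by chelation to the O6 ether.

16 ⇒ 15 ⇒ 14. The C7 oxidation level is adjusted and O7 is re-silylated. C7 is carried as a protected carbinol so that C6 and C8 are never α to a ketone during the basic chain-building steps.

14 ⇒ 13. The C1=C10 double bond is cut (ring-closing metathesis). The ring becomes an open triene whose stereocentres are all in place. The forward closure needs high dilution, relies on ring size for the Z geometry, and must start from the C1 vinyl end.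

13 ⇒ 12 ⇒ 11 ⇒ 10 ⇒ 9. The C2–C3 single bond (allyl coupling) and the C4=C5 double bond (stabilised ylide) are cut. A stabilised, α-branched ylide is chosen over a one-step union with a branched sulfone, because it gives the E-trisubstituted olefin dependably. The cost is a substitution that must occur at C3 and not at C5.

9 ⇒ 8 ⇒ 7 ⇒ 6 ⇒ 5. The C5 aldehyde is returned to a primary alcohol, and the O6 benzyl ether to a benzylidene acetal of the terminal diol. This places the chelating ether on O6 without a separate differentiation step. The forward steps require selective hydrolysis of the terminal dioxolane and a regioselective reductive acetal opening.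

5 ⇒ 4 ⇒ 3 ⇒ 2 ⇒ 1. The C10=CH2 bond, the C10–CH3 bond and the lactone oxidation level are removed. The lactone carbon of 2 is already at the oxidation level needed for C10, and opening the furanose frees O7 alone. C6, C8 and C9 (and C7 for the time being) all come from 1. The forward steps require mono-addition to a lactone and olefination of a hemiketal.

## Other disconnections considered

Alternative 1: The cut is the transannular C4–C9 bond, which folds the ten-membered ring back to the trans-fused decalin hydroxy mesylate A1 (ring A holds the future C1=C10 olefin; ring B carries the C5 mesylate, the C6 silyl ether and the C7 ketal). In the forward step the C9 alkoxide of A1 undergoes a Grob fragmentation to the cyclodecadienone A2: the C4–C9 bond, antiperiplanar to the equatorial C5–O sulfonate bond, breaks while C9=O and C4=C5 form.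
- In its favour: the process is concerted and stereospecific, needs no high dilution, and both olefin geometries follow from the rigid bicycle (E from the antiperiplanar array, Z because the ring A olefin is cis). On ring formation and olefin geometry it is better than the metathesis closure of 13.
- Against it here: A2 has no oxygen at C8, a ketone at C9, only a masked ketone at C7, and neither C11–C13 nor the acyl group. After fragmentation the route would need oxygenation at C8 between two carbonyl-level carbons, stereoselective reduction at C9, and then the same C7 alkynylation and carbonylation as in the chosen plan.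
- Comparison: C8 and C9 would be set by substrate control on a flexible ring instead of being taken from a sugar, and an enantioselective route to A1 with four stereocentres is long. The mechanism of the ring-forming event is more reliable, but the stereochemical security and the step economy are expected to be worse.

Alternative 2: The cut is double, C5–C6 and C4–CH3, opening the ring to the ynal A3. In the forward step zerovalent nickel (Ni(cod)2, PBu3) couples aldehyde and alkyne oxidatively to an oxanickelacycle, Me2Zn transmetallates, and reductive elimination gives the allylic alcohol A4. C6 and the methyl group add syn across the alkyne (E olefin), and the ring and the C6 carbinol form in the same event.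
- In its favour: it has the highest bond-forming density of all the plans. The E geometry follows from the mechanism, equal in reliability to the ylide solution and better in step count for the C1–C5 portion.
- Against it here: C6 would be created during macrocyclisation next to the fully substituted C7 with only transannular bias, whereas the chosen route takes C6 from the sugar. A strained ten-membered ring must compete with oligomerisation and with simple reductive coupling. A4 still needs its 2-(silyloxymethyl)vinyl group raised to the acid level and lactonised beside a new allylic alcohol, several redox and protection steps where CO insertion on 27 needs one. The C7 carbinol of A3 also has to be made by a diastereoselective addition, so the issue of step 16 is not avoided.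
- Comparison: more convergent, but stereochemically less secure.

Alternative 3: The cut is C9–C10, opening to the iodo aldehyde A5 with lactone, O8 ester and a C7 silyl ether in place. In the forward step CrCl2 with catalytic NiCl2 turns the Z-iodoalkene into an alkenylchromium species that adds to the C9 aldehyde with retention of olefin geometry, giving A6, one desilylation away from the target.
- In its favour: the Z olefin is fixed before ring closure, which is equal or better than metathesis, where Z rests on ring strain. The coupling tolerates esters, and the end game after ring closure is as short as in the chosen plan, an equal point.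
- Against it here: the C9 stereocentre would be created in the ring closure on an α-acyloxy aldehyde with uncertain facial bias. The resulting chromium alkoxide sits next to the O8 ester, which invites acyl migration, and the α-acyloxy aldehyde is prone to epimerisation and elimination. The Michael-acceptor lactone would also have to be carried through fragment assembly.
- Comparison: in the chosen plan C9 comes from the sugar and the ring closure forms no stereocentre. Step count is comparable, stereochemical risk is higher.

Key step: step 25

Assumption: the numbering C1–C13 of the target is used for every intermediate (D-mannose C1–C6 become C10–C5); PMB = 4-methoxybenzyl, TBS = tert-butyldimethylsilyl, TES = triethylsilyl.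

## Route

Step 1
Reactants: 1 2,3:5,6-di-O-isopropylidene-α-D-mannofuranose
Product: 2 2,3:5,6-di-O-isopropylidene-D-mannono-1,4-lactone
Conditions: TEMPO (cat.), PhI(OAc)2, CH2Cl2, rt
Reagents that add atoms: none
Why: Oxoammonium (TEMPO) oxidation of a lactol to the lactone; no stereocentre is touched and both acetonides are inert to the neutral conditions.

Step 2
Reactants: 2 2,3:5,6-di-O-isopropylidene-D-mannono-1,4-lactone
Product: 3 1-deoxy-3,4:6,7-di-O-isopropylidene-D-manno-hept-2-ulofuranose (methyl hemiketal, anomeric mixture)
Conditions: MeLi (1.05 equiv), THF, −78 °C; then aq. NH4Cl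
Reagents that add atoms: methyllithium, [Li]C
Why: Single addition of an organolithium to a γ-lactone; the lithium hemiketalate is stable at −78 °C, so a second addition is avoided and C10 gains its methyl group.

Step 3
Reactants: 3 methyl hemiketal
Product: 4 open-chain alcohol with C10 isopropenyl, 8,9-O- and 5,6-O-isopropylidene and free 7-OH (1,2-dideoxy-3,4:6,7-di-O-isopropylidene-2-C-methyl-D-manno-hept-1-enitol)
Conditions: Ph3PCH3Br, KOtBu, THF, 0 °C → reflux
Reagents that add atoms: methyltriphenylphosphonium bromide, C[P+](c1ccccc1)(c1ccccc1)c1ccccc1.[Br-]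
Why: Wittig methylenation of the open hydroxy-ketone form of the hemiketal, drawn from the ring–chain equilibrium by excess ylide; it completes the C10 isopropenyl group and leaves O7 as the only free hydroxyl, while C9 is held in the cis-dioxolane and is not expected to epimerise.

Step 4
Reactants: 4 open-chain 7-alcohol
Product: 5 7-O-TBS ether of 4
Conditions: TBSOTf, 2,6-lutidine, CH2Cl2, −78 → 0 °C
Reagents that add atoms: tert-butyldimethylsilyl triflate, CC(C)(C)[Si](C)(C)OS(=O)(=O)C(F)(F)F
Why: Silyl triflate silylation of a hindered secondary alcohol; TBS survives the acetal chemistry ahead and is removed by fluoride once the ring exists.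

Step 5
Reactants: 5 7-O-TBS bis-acetonide
Product: 6 5,6-diol (7-O-TBS, 8,9-O-isopropylidene, C10 isopropenyl)
Conditions: AcOH/H2O (3:2), rt
Reagents that add atoms: none
Why: Selective acetal hydrolysis; the terminal dioxolane (primary plus secondary oxygen) is cleaved much faster than the internal cis-disubstituted one, and the hindered secondary TBS ether tolerates dilute acetic acid.

Step 6
Reactants: 6 5,6-diol
Product: 7 5,6-O-(4-methoxybenzylidene) acetal of 6 (both acetal epimers)
Conditions: 4-MeOC6H4CH(OMe)2, PPTS (cat.), CH2Cl2, rt
Reagents that add atoms: 4-methoxybenzaldehyde dimethyl acetal, COc1ccc(C(OC)OC)cc1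
Why: Acid-catalysed transacetalisation of the 1,2-diol; either acetal epimer serves in the next step.

Step 7
Reactants: 7 4-methoxybenzylidene acetal
Product: 8 primary C5 alcohol with 6-O-PMB (7-O-TBS, 8,9-O-isopropylidene, C10 isopropenyl)
Conditions: iBu2AlH, CH2Cl2, −78 → 0 °C
Reagents that add atoms: none
Why: Regioselective reductive acetal opening; aluminium binds the less hindered primary oxygen, the C–O5 bond ionises and hydride leaves the PMB group on the secondary O6.

Step 8
Reactants: 8 primary C5 alcohol
Product: 9 C5 aldehyde (6-O-PMB, 7-O-TBS, 8,9-O-isopropylidene, C10 isopropenyl)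
Conditions: Dess–Martin periodinane, NaHCO3, CH2Cl2, 0 °C → rt
Reagents that add atoms: none
Why: Buffered hypervalent-iodine oxidation to the α-alkoxy aldehyde without epimerising C6; the aldehyde is used crude.

Step 9
Reactants: 9 C5 aldehyde
Product: 10 ethyl (E)-enoate (C4=C5 with methyl on C4, ester carbon = C3)
Conditions: Ph3P=C(CH3)CO2Et, CH2Cl2, rt
Reagents that add atoms: ethyl 2-(triphenylphosphoranylidene)propanoate, CCOC(=O)C(C)=P(c1ccccc1)(c1ccccc1)c1ccccc1
Why: Wittig olefination with a stabilised α-branched ylide, which is dependably E-selective for trisubstituted enoates; this fixes E-C4=C5 and the C4 methyl group under neutral, salt-free conditions.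

Step 10
Reactants: 10 ethyl (E)-enoate
Product: 11 (E)-allylic alcohol (C3–OH)
Conditions: iBu2AlH (2.5 equiv), CH2Cl2, −78 °C
Reagents that add atoms: none
Why: 1,2-Reduction of the conjugated ester to the allylic alcohol; the olefin geometry is retained and ethers and the acetonide are inert.

Step 11
Reactants: 11 (E)-allylic alcohol
Product: 12 (E)-allylic bromide (C3–Br)
Conditions: CBr4, PPh3, 2,6-lutidine, CH2Cl2, 0 °C
Reagents that add atoms: carbon tetrabromide, BrC(Br)(Br)Br
Why: Appel bromination by SN2 displacement at the primary allylic carbon under buffered neutral conditions; the bromide is used at once.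

Step 12
Reactants: 12 (E)-allylic bromide
Product: 13 triene (C1 vinyl, (4E)-C4=C5, C10 isopropenyl; 6-O-PMB, 7-O-TBS, 8,9-O-isopropylidene)
Conditions: CH2=CHCH2MgBr, THF, −78 → 0 °C
Reagents that add atoms: allylmagnesium bromide, C=CC[Mg]Br
Why: Allyl–allyl coupling by SN2 displacement at the primary allylic bromide; attack at C5 (SN2′) is disfavoured by the branched C6 centre, and the reagent supplies C2, C1 and the sacrificial terminal methylene.

Step 13
Reactants: 13 triene
Product: 14 (1(10)Z,4E)-4,10-dimethylcyclodeca-1(10),4-diene with 6-O-PMB, 7-O-TBS and 8,9-O-isopropylidene (C6–C9 from D-mannose)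
Conditions: second-generation Grubbs catalyst (H2IMes)(PCy3)Cl2Ru=CHPh (15 mol %, in portions), toluene (1 mM), 80 °C
Reagents that add atoms: none
Why: Ring-closing olefin metathesis; ruthenium loads on the monosubstituted C1 olefin, and from that carbene only closure onto the C10 isopropenyl group is productive (closure on C4=C5 would give a cyclobutene). The ten-membered ring, already holding an E olefin, should accept the new olefin only as Z, and the cis-dioxolane on C8/C9 and high dilution favour cyclisation.

Step 14
Reactants: 14 ring 7-O-TBS ether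
Product: 15 ring 7-ol (6-O-PMB, 8,9-O-isopropylidene)
Conditions: Bu4NF, THF, rt
Reagents that add atoms: none
Why: Fluoride cleavage of the only silyl ether; the PMB ether and the acetonide are inert.

Step 15
Reactants: 15 ring 7-ol
Product: 16 ring 7-ketone (6-O-PMB, 8,9-O-isopropylidene)
Conditions: Dess–Martin periodinane, NaHCO3, CH2Cl2, rt
Reagents that add atoms: none
Why: Buffered hypervalent-iodine oxidation of the secondary alcohol; non-basic conditions protect the α-stereocentres C6 and C8.

Step 16
Reactants: 16 ring 7-ketone
Product: 17 ring (7R)-7-ethynyl-7-ol (6-O-PMB, 8,9-O-isopropylidene)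
Conditions: MgBr2·OEt2, CH2Cl2, −78 °C; then HC≡CMgBr (THF), −78 → −20 °C
Reagents that add atoms: ethynylmagnesium bromide, C#C[Mg]Br
Why: Chelation-controlled (Cram chelate) 1,2-addition of an alkynyl Grignard reagent; magnesium bridges the C7 carbonyl and the PMB ether oxygen on C6, which puts C5 and the ring on one face, so ethynyl should enter from the open face anti to C5 and give the 7R carbinol with OH cis to O6. The Felkin–Anh preference at C8 points the same way.

Step 17
Reactants: 17 ring ethynyl carbinol acetonide
Product: 18 ring 7-ethynyl-7,8,9-triol (6-O-PMB)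
Conditions: AcOH/H2O/THF (3:1:1), 50 °C
Reagents that add atoms: none
Why: Acetal hydrolysis under weakly acidic conditions that leave the PMB ether, the tertiary propargylic alcohol and the oxygen-deactivated 1,5-diene untouched.

Step 18
Reactants: 18 ring triol
Product: 19 ring 7-ethynyl-7,8-diol with 9-O-TES (6-O-PMB)
Conditions: TESCl (1.1 equiv), imidazole, CH2Cl2, −40 → −20 °C
Reagents that add atoms: chlorotriethylsilane, CC[Si](Cl)(CC)CC
Why: Sterically governed monosilylation; O9–H is an ordinary allylic secondary alcohol whereas O8–H is flanked by the fully substituted C7, and the tertiary O7–H does not react with a silyl chloride.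

Step 19
Reactants: 20 tiglic acid ((E)-2-methylbut-2-enoic acid)
Product: 21 (E)-2-methylbut-2-en-1-ol
Conditions: LiAlH4, Et2O, 0 °C → rt
Reagents that add atoms: none
Why: Hydride reduction of the unsaturated acid at the carboxyl group only; the E geometry is retained.

Step 20
Reactants: 21 (E)-2-methylbut-2-en-1-ol
Product: 22 [(2R,3R)-2,3-dimethyloxiran-2-yl]methanol
Conditions: Ti(OiPr)4 (cat.), D-(−)-diethyl tartrate (cat.), tBuOOH, 4 Å sieves, CH2Cl2, −20 °C
Reagents that add atoms: tert-butyl hydroperoxide, CC(C)(C)OO
Why: Sharpless asymmetric epoxidation; the D-(−)-tartrate ligand delivers oxygen to the face that gives the (2R,3R)-epoxy alcohol, setting both oxirane stereocentres under reagent control, while the E olefin fixes their relative configuration.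

Step 21
Reactants: 22 [(2R,3R)-2,3-dimethyloxiran-2-yl]methanol
Product: 23 (2S,3R)-2,3-dimethyloxirane-2-carboxylic acid
Conditions: TEMPO (cat.), PhI(OAc)2 (2.2 equiv), MeCN/H2O (1:1), rt
Reagents that add atoms: water, O
Why: Oxoammonium oxidation of the primary alcohol through the aldehyde hydrate to the acid; the oxirane is untouched and the C2 descriptor changes from R to S only through the priority rules.

Step 22
Reactants: 19 ring 7,8-diol with 9-O-TES; 23 (2S,3R)-2,3-dimethyloxirane-2-carboxylic acid
Product: 25 ring 8-O-[(2S,3R)-2,3-dimethyloxirane-2-carbonyl] ester with 7-OH, 9-O-TES and 6-O-PMB, via mixed anhydride 24 (not isolated)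
Conditions: 23, 2,4,6-Cl3C6H2COCl, Et3N, THF, 0 °C → rt; then 19, DMAP, toluene, rt → 45 °C
Reagents that add atoms: none
Why: Yamaguchi esterification; the mixed anhydride acylates the only secondary hydroxyl (O8–H), the tertiary O7–H is inert to acyl transfer, and the non-acidic conditions spare the oxirane.

Step 23
Reactants: 25 ring 8-ester 7-ol
Product: 26 ring 7,9-bis-O-TES ether with 8-O-epoxyacyl and 6-O-PMB
Conditions: TESOTf, 2,6-lutidine, CH2Cl2, −78 °C
Reagents that add atoms: triethylsilyl triflate, CC[Si](CC)(CC)OS(=O)(=O)C(F)(F)F
Why: Silyl triflate silylation of the tertiary propargylic alcohol at low temperature, buffered by lutidine so that the electron-poor glycidic oxirane is not activated.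

Step 24
Reactants: 26 ring 6-O-PMB ether
Product: 27 ring 6-ol 7-ethynyl carbinol with 7,9-bis-O-TES and 8-O-epoxyacyl (6R,7R,8R,9R)
Conditions: DDQ, CH2Cl2/pH 7 buffer (10:1), 0 °C
Reagents that add atoms: none
Why: Oxidative cleavage of the PMB ether by benzylic hydride abstraction and hydrolysis of the oxocarbenium ion; silyl ethers, oxirane, alkyne and trisubstituted olefins are inert to buffered DDQ.

Step 25
Reactants: 27 ring 6-ol 7-ethynyl carbinol with 7,9-bis-O-TES and 8-O-epoxyacyl
Product: 28 7,9-bis-O-TES ether of the target
Conditions: PdCl2 (10 mol %), PPh3 (20 mol %), SnCl2 (10 mol %), CO (5 atm), MeCN, 65 °C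
Reagents that add atoms: carbon monoxide, [C-]#[O+]
Why: Under CO the divalent palladium chloride/phosphine/tin system binds CO, and the free C6 hydroxyl attacks it to give an alkoxycarbonyl–palladium complex (C12–O6). The pendant ethynyl group then inserts syn into the palladium–acyl bond, forming C11–C12 and placing palladium on C13. Protonolysis of the alkenyl–palladium bond by the HCl released in the first stage gives the exocyclic methylene and returns divalent palladium. The closest known reaction type is the palladium-catalysed cyclocarbonylation of but-3-yn-1-ols to α-methylene-γ-butyrolactones. The one ring closed is the five-membered lactone, in the 5-exo-dig mode, trans-fused across C6–C7 as the existing configurations dictate; no stereocentre is created. The step needs closure through O6 only, which is secured because O7 and O9 are silylated and O8 is acylated, so four- and six-membered lactones cannot form. No base or enolate is involved, so the C7–O bond, the glycidic ester and the diene are not exposed to elimination, conjugate addition or isomerisation, and SnCl2 is kept equimolar to palladium to limit the Lewis acid load.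

Step 26
Reactants: 28 7,9-bis-O-TES ether of the target
Product: 29 CNP0420662.1 (target)
Conditions: HF·pyridine, pyridine, THF, 0 °C → rt
Reagents that add atoms: none
Why: Fluoride cleavage of both triethylsilyl ethers under buffered, weakly acidic conditions, which avoids base-induced acyl migration from O8, conjugate addition to the methylene lactone and elimination at C7.

## Compound list

1 | 2,3:5,6-di-O-isopropylidene-α-D-mannofuranose | O[C@H]1O[C@H]([C@H]2COC(C)(C)O2)[C@@H]3OC(C)(C)O[C@H]13 | starting material
2 | 2,3:5,6-di-O-isopropylidene-D-mannono-1,4-lactone | O=C1O[C@H]([C@H]2COC(C)(C)O2)[C@@H]3OC(C)(C)O[C@H]13 | intermediate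
3 | 1-deoxy-3,4:6,7-di-O-isopropylidene-D-manno-hept-2-ulofuranose (methyl hemiketal, anomeric mixture) | CC1(O)O[C@H]([C@H]2COC(C)(C)O2)[C@@H]3OC(C)(C)O[C@H]13 | intermediate
4 | open-chain 7-alcohol: C10 isopropenyl, 8,9-O- and 5,6-O-isopropylidene (1,2-dideoxy-3,4:6,7-di-O-isopropylidene-2-C-methyl-D-manno-hept-1-enitol) | C=C(C)[C@H]1OC(C)(C)O[C@H]1[C@H](O)[C@H]2COC(C)(C)O2 | intermediate
5 | 7-O-TBS ether of 4 | C=C(C)[C@H]1OC(C)(C)O[C@H]1[C@H](O[Si](C)(C)C(C)(C)C)[C@H]2COC(C)(C)O2 | intermediate
6 | 5,6-diol (7-O-TBS, 8,9-O-isopropylidene, C10 isopropenyl) | C=C(C)[C@H]1OC(C)(C)O[C@H]1[C@H](O[Si](C)(C)C(C)(C)C)[C@H](O)CO | intermediate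
7 | 5,6-O-(4-methoxybenzylidene) acetal of 6 (both acetal epimers) | C=C(C)[C@H]1OC(C)(C)O[C@H]1[C@H](O[Si](C)(C)C(C)(C)C)[C@H]2COC(c3ccc(OC)cc3)O2 | intermediate
8 | primary C5 alcohol, 6-O-PMB, 7-O-TBS, 8,9-O-isopropylidene, C10 isopropenyl | C=C(C)[C@H]1OC(C)(C)O[C@H]1[C@H](O[Si](C)(C)C(C)(C)C)[C@H](OCc2ccc(OC)cc2)CO | intermediate
9 | C5 aldehyde, 6-O-PMB, 7-O-TBS, 8,9-O-isopropylidene, C10 isopropenyl | C=C(C)[C@H]1OC(C)(C)O[C@H]1[C@H](O[Si](C)(C)C(C)(C)C)[C@H](OCc2ccc(OC)cc2)C=O | intermediate
10 | ethyl (E)-enoate (C4=C5, methyl on C4, ester carbon C3) | C=C(C)[C@H]1OC(C)(C)O[C@H]1[C@H](O[Si](C)(C)C(C)(C)C)[C@H](OCc2ccc(OC)cc2)/C=C(\C)C(=O)OCC | intermediate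
11 | (E)-allylic alcohol (C3–OH) | C=C(C)[C@H]1OC(C)(C)O[C@H]1[C@H](O[Si](C)(C)C(C)(C)C)[C@H](OCc2ccc(OC)cc2)/C=C(\C)CO | intermediate
12 | (E)-allylic bromide (C3–Br) | C=C(C)[C@H]1OC(C)(C)O[C@H]1[C@H](O[Si](C)(C)C(C)(C)C)[C@H](OCc2ccc(OC)cc2)/C=C(\C)CBr | intermediate
13 | triene: C1 vinyl, (4E)-C4=C5, C10 isopropenyl; 6-O-PMB, 7-O-TBS, 8,9-O-isopropylidene | C=C(C)[C@H]1OC(C)(C)O[C@H]1[C@H](O[Si](C)(C)C(C)(C)C)[C@H](OCc2ccc(OC)cc2)/C=C(\C)CCC=C | intermediate
14 | (1(10)Z,4E)-4,10-dimethylcyclodeca-1(10),4-diene, 6-O-PMB, 7-O-TBS, 8,9-O-isopropylidene | COc1ccc(CO[C@@H]2/C=C(\C)CC/C=C(/C)[C@H]3OC(C)(C)O[C@H]3[C@@H]2O[Si](C)(C)C(C)(C)C)cc1 | intermediate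
15 | ring 7-ol, 6-O-PMB, 8,9-O-isopropylidene | COc1ccc(CO[C@@H]2/C=C(\C)CC/C=C(/C)[C@H]3OC(C)(C)O[C@H]3[C@@H]2O)cc1 | intermediate
16 | ring 7-ketone, 6-O-PMB, 8,9-O-isopropylidene | COc1ccc(CO[C@@H]2/C=C(\C)CC/C=C(/C)[C@H]3OC(C)(C)O[C@H]3C2=O)cc1 | intermediate
17 | ring (7R)-7-ethynyl-7-ol, 6-O-PMB, 8,9-O-isopropylidene | COc1ccc(CO[C@@H]2/C=C(\C)CC/C=C(/C)[C@H]3OC(C)(C)O[C@H]3[C@@]2(O)C#C)cc1 | intermediate
18 | ring 7-ethynyl-7,8,9-triol, 6-O-PMB | COc1ccc(CO[C@@H]2/C=C(\C)CC/C=C(/C)[C@@H](O)[C@@H](O)[C@@]2(O)C#C)cc1 | intermediate
19 | ring 7-ethynyl-7,8-diol, 9-O-TES, 6-O-PMB | COc1ccc(CO[C@@H]2/C=C(\C)CC/C=C(/C)[C@@H](O[Si](CC)(CC)CC)[C@@H](O)[C@@]2(O)C#C)cc1 | intermediate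
20 | tiglic acid | C/C=C(\C)C(=O)O | starting material
21 | (E)-2-methylbut-2-en-1-ol | C/C=C(\C)CO | intermediate
22 | [(2R,3R)-2,3-dimethyloxiran-2-yl]methanol | OC[C@@]1(C)O[C@@H]1C | intermediate
23 | (2S,3R)-2,3-dimethyloxirane-2-carboxylic acid | OC(=O)[C@@]1(C)O[C@@H]1C | intermediate
24 | mixed anhydride of 23 with 2,4,6-trichlorobenzoic acid (not isolated) | O=C(OC(=O)[C@@]1(C)O[C@@H]1C)c1c(Cl)cc(Cl)cc1Cl | intermediate
25 | ring 8-O-[(2S,3R)-2,3-dimethyloxirane-2-carbonyl] ester, 7-OH, 9-O-TES, 6-O-PMB | COc1ccc(CO[C@@H]2/C=C(\C)CC/C=C(/C)[C@@H](O[Si](CC)(CC)CC)[C@@H](OC(=O)[C@@]3(C)O[C@@H]3C)[C@@]2(O)C#C)cc1 | intermediate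
26 | ring 7,9-bis-O-TES, 8-O-epoxyacyl, 6-O-PMB | COc1ccc(CO[C@@H]2/C=C(\C)CC/C=C(/C)[C@@H](O[Si](CC)(CC)CC)[C@@H](OC(=O)[C@@]3(C)O[C@@H]3C)[C@@]2(O[Si](CC)(CC)CC)C#C)cc1 | intermediate
27 | ring 6-ol 7-ethynyl carbinol, 7,9-bis-O-TES, 8-O-epoxyacyl (6R,7R,8R,9R) | O[C@@H]1/C=C(\C)CC/C=C(/C)[C@@H](O[Si](CC)(CC)CC)[C@@H](OC(=O)[C@@]2(C)O[C@@H]2C)[C@]1(C#C)O[Si](CC)(CC)CC | intermediate
28 | 7,9-bis-O-TES ether of the target | C=C1C(=O)O[C@@H]2/C=C(\C)CC/C=C(/C)[C@@H](O[Si](CC)(CC)CC)[C@@H](OC(=O)[C@@]3(C)O[C@@H]3C)[C@@]12O[Si](CC)(CC)CC | intermediate
29 | CNP0420662.1 | C=C1C(=O)O[C@@H]2/C=C(\C)CC/C=C(/C)[C@@H](O)[C@@H](OC(=O)[C@@]3(C)O[C@@H]3C)[C@@]12O | target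

## Step count and least certain steps

Total: 26 steps. Longest linear sequence: 23 steps (steps 1–18 and 22–26); the acid branch is steps 19–21.

Step 25 (key step). The Lewis-acidic tin chloride or traces of HCl may open the oxirane or strip a silyl ether, and alkoxycarbonylation at the hindered O6 may be slow enough for alkyne oligomerisation to take over. The fallback introduces C12 through a vinyl halide. Setting out from 27, hydrostannation with Bu3SnH catalysed by Mo(CO)3(CNtBu)3 should place tin on the internal carbon C11 and give the vinylstannane F1. Iododestannylation (I2, CH2Cl2, −78 °C) gives the 2-iodoalkene F2. Pd(PPh3)4, CO (1 atm) and K2CO3 in MeCN at 50 °C then close the lactone by oxidative addition of zerovalent palladium, CO insertion and capture of the acylpalladium by O6–H, and the route is rejoined at 28.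

Step 13. Intermolecular metathesis through the reactive C1 vinyl group may outrun the strained ten-membered closure onto the 1,1-disubstituted C10 olefin, or a six-membered closure between C10 and C5 may expel the C1–C4 chain. The fallback closes the ring on a different substrate. Setting out from 13, Bu4NF gives the acyclic alcohol F3 and Dess–Martin periodinane the acyclic C7 ketone F4. Metathesis is then run on F4, whose planar C7 without the bulky silyl ether changes the torsional preferences of the tether, and the closure returns to the route at 16.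

Step 16. Facial selectivity may be poor if the ring conformation overrides the chelate, and the α,α′-dialkoxy ketone may enolise. The fallback moves the addition to the open chain. It sets out from 13 and passes through F3 and F4 as described for step 13. On the open-chain ketone F4, TMSC≡CMgBr with MgBr2·OEt2 in CH2Cl2 at −78 °C should add under Cram-chelate control by the O6 ether, reinforced by the Felkin–Anh preference at C8, to give the acyclic silylalkynyl carbinol F5. Ring-closing metathesis (the silylated alkyne is inert to the ruthenium carbene) gives the ring silylalkynyl carbinol F6, and K2CO3 in MeOH removes the C-silyl group to rejoin the route at 17.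

Step 3. The ring–chain equilibrium may keep the hemiketal closed so that olefination stalls, or the basic ylide may epimerise C9 or trigger β-elimination of the dioxolane oxygen. The fallback makes the methyl ketone in open-chain form. Setting out from 2, MeNH(OMe)·HCl with Me3Al opens the lactone to the hydroxy Weinreb amide F7. TBSOTf with 2,6-lutidine gives its silyl ether F8, and MeMgBr gives the open-chain methyl ketone F9. Methylenation with Ph3P=CH2 then returns to the route at 5.

Step 18. Regioselection between O9–H and O8–H may be insufficient, or the silyl group may migrate between them. The fallback distinguishes the two hydroxyls by oxidation state. Setting out from 18, MnO2 oxidises only the allylic C9 carbinol to the enone diol F10. Yamaguchi acylation with 23 can then occur only at O8 and gives the keto ester F11. Reagent-controlled reduction with an oxazaborolidine (CBS) catalyst and BH3·SMe2 restores the 9R carbinol as the hydroxy ester F12. TESOTf (2.5 equiv) with 2,6-lutidine silylates O9 and O7 in one operation, returning to the route at 26.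

## Further compounds

F1 | step 25 | C11-tributylstannyl alkene from 27 (C11(SnBu3)=C13H2) | O[C@@H]1/C=C(\C)CC/C=C(/C)[C@@H](O[Si](CC)(CC)CC)[C@@H](OC(=O)[C@@]2(C)O[C@@H]2C)[C@]1(C(=C)[Sn](CCCC)(CCCC)CCCC)O[Si](CC)(CC)CC
F2 | step 25 | C11-iodo alkene from 27 (C11(I)=C13H2) | O[C@@H]1/C=C(\C)CC/C=C(/C)[C@@H](O[Si](CC)(CC)CC)[C@@H](OC(=O)[C@@]2(C)O[C@@H]2C)[C@]1(C(I)=C)O[Si](CC)(CC)CC
F3 | step 13 | acyclic 7-alcohol (desilylated 13) | C=C(C)[C@H]1OC(C)(C)O[C@H]1[C@H](O)[C@H](OCc2ccc(OC)cc2)/C=C(\C)CCC=C
F4 | step 13 | acyclic 7-ketone triene | C=C(C)[C@H]1OC(C)(C)O[C@H]1C(=O)[C@H](OCc2ccc(OC)cc2)/C=C(\C)CCC=C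
F5 | step 16 | acyclic (7R)-7-[(trimethylsilyl)ethynyl] carbinol | C=C(C)[C@H]1OC(C)(C)O[C@H]1[C@@](O)(C#C[Si](C)(C)C)[C@H](OCc2ccc(OC)cc2)/C=C(\C)CCC=C
F6 | step 16 | ring (7R)-7-[(trimethylsilyl)ethynyl] carbinol (C-silyl derivative of 17) | COc1ccc(CO[C@@H]2/C=C(\C)CC/C=C(/C)[C@H]3OC(C)(C)O[C@H]3[C@@]2(O)C#C[Si](C)(C)C)cc1
F7 | step 3 | N-methoxy-N-methyl-2,3:5,6-di-O-isopropylidene-D-mannonamide (free 4-OH) | CON(C)C(=O)[C@H]1OC(C)(C)O[C@H]1[C@H](O)[C@H]2COC(C)(C)O2
F8 | step 3 | 4-O-TBS ether of F7 | CON(C)C(=O)[C@H]1OC(C)(C)O[C@H]1[C@H](O[Si](C)(C)C(C)(C)C)[C@H]2COC(C)(C)O2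
F9 | step 3 | open-chain C10 methyl ketone, 7-O-TBS, 8,9-O- and 5,6-O-isopropylidene | CC(=O)[C@H]1OC(C)(C)O[C@H]1[C@H](O[Si](C)(C)C(C)(C)C)[C@H]2COC(C)(C)O2
F10 | step 18 | ring 9-ketone 7,8-diol, 6-O-PMB | COc1ccc(CO[C@@H]2/C=C(\C)CC/C=C(/C)C(=O)[C@@H](O)[C@@]2(O)C#C)cc1
F11 | step 18 | ring 9-ketone 8-O-epoxyacyl ester, 7-OH, 6-O-PMB | COc1ccc(CO[C@@H]2/C=C(\C)CC/C=C(/C)C(=O)[C@@H](OC(=O)[C@@]3(C)O[C@@H]3C)[C@@]2(O)C#C)cc1
F12 | step 18 | ring 7,9-diol 8-O-epoxyacyl ester, 6-O-PMB | COc1ccc(CO[C@@H]2/C=C(\C)CC/C=C(/C)[C@@H](O)[C@@H](OC(=O)[C@@]3(C)O[C@@H]3C)[C@@]2(O)C#C)cc1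
A1 | alternative 1 | trans-decalin C9-hydroxy C5-mesylate, 6-O-TBS, 7-dioxolane | CC1=CCC[C@@]2(C)[C@H](OS(C)(=O)=O)[C@@H](O[Si](C)(C)C(C)(C)C)C3(OCCO3)C[C@]12O
A2 | alternative 1 | (2Z,6E)-cyclodecadienone, 6-O-TBS, 7-dioxolane | CC(C)(C)[Si](C)(C)O[C@@H]1/C=C(\C)CC/C=C(/C)C(=O)CC12OCCO2
A3 | alternative 2 | acyclic ynal (C6 aldehyde, C4≡C5 terminal alkyne), 7-O-TES, 8-O-PMB, 9-O-TBS | CC[Si](CC)(CC)OCC(=C)[C@@](O[Si](CC)(CC)CC)(C=O)[C@H](OCc1ccc(OC)cc1)[C@H](O[Si](C)(C)C(C)(C)C)/C(C)=C\CCC#C
A4 | alternative 2 | ten-membered 6-ol with masked lactone, 8-O-PMB | CC[Si](CC)(CC)OCC(=C)[C@@]1(O[Si](CC)(CC)CC)[C@H](O)/C=C(\C)CC/C=C(/C)[C@@H](O[Si](C)(C)C(C)(C)C)[C@H]1OCc1ccc(OC)cc1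
A5 | alternative 3 | acyclic lactone with C9 aldehyde and (Z)-C10 iodoalkene, 7-O-TBS, 8-O-epoxyacyl | C=C1C(=O)O[C@H](/C=C(\C)CC/C=C(/C)I)[C@@]1(O[Si](C)(C)C(C)(C)C)[C@H](OC(=O)[C@@]2(C)O[C@@H]2C)C=O
A6 | alternative 3 | 7-O-TBS ether of the target | C=C1C(=O)O[C@@H]2/C=C(\C)CC/C=C(/C)[C@@H](O)[C@@H](OC(=O)[C@@]3(C)O[C@@H]3C)[C@@]12O[Si](C)(C)C(C)(C)C
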